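**Assumption:** the target is drawn as the free tris(hydrogen sulfate). Aryl hydrogen sulfates are stable only as salts, so 22 and 23 would be made and handled as their trisodium salts; they are named and listed here in the acid form of the target structure.

## The problem

Rhamnetin 3,5,4'-tri-O-sulfate is a flavonol. Ring A is fused to the 4-pyranone ring C, ring B sits on C2, and an enolic oxygen sits on C3. The molecule has no stereocentre, so the difficulty lies entirely in regiochemistry and in telling five oxygen atoms apart. They must end in three states: a methyl ether at 7-O, a free phenol at 3'-O, and sulfate monoesters at 3-O, 5-O and 4'-O. Hence 5-O must be distinguished from 7-O on ring A, and 4'-O from its ortho neighbour 3'-O on ring B. Aryl sulfate monoesters are anionic, water-soluble and cleaved by acid, and they would not survive Lewis acids, organolithium reagents or oxidants. They must therefore go on last, and only a neutral operation may follow. The 5-hydroxyl is hydrogen-bonded to the C4 carbonyl, which helps its selective unmasking beside 7-OMe but makes it the hardest position to sulfate. Ring A carries O1 on C8a, the acyl carbon C4 on the adjacent C4a, and 5-O on C5 next to C4a. That is the pattern left when an aryne with a methoxy group beside the triple bond inserts into the acyl–oxygen bond of a carboxylic acid. If the acid is an arylpropiolic acid, its alkyne supplies C2, C3 and ring B, and ring C can close in the same flask.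

## Retrosynthesis

**23 from 22 (benzyl C–O bond at 3'-O).** Sulfating a free catechol selectively at 4'-O is not dependable, so 3'-O must stay masked through the sulfation. Any group removed afterwards by acid, fluoride or a Lewis acid would endanger the sulfates. A benzyl ether is removed by hydrogenolysis at neutral pH, which should leave aryl sulfate salts and the C2=C3 bond alone.

**22 from 21 (three O–S bonds).** In 21 the three hydroxyls to be sulfated are free and no other hydroxyl is present. Exhaustive sulfation therefore raises no regiochemical question. The forward step only has to be forcing enough to reach the chelated 5-OH.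

**21 from 19 through 20 (O–CH3 at 5-O, acetal at 4'-O).** The only real difference between 5-OMe and 7-OMe is that 5-OMe can chelate a metal together with the C4 carbonyl. A chelating magnesium halide with a nucleophilic counter-ion uses this, and should spare the benzyl ether, which a boron trihalide would not. The MOM (methoxymethyl) group at 4'-O has done its work after the oxidation step, so it is removed in the same pot by acidic methanolysis. Any premature MOM loss converges on the same product 21.

**19 from 17 (C3–O bond).** An alkynoic acid delivers C3 as CH, so the 3-oxygen cannot come through the ring-forming step. Epoxidation of the flavone C2=C3 bond and acid-induced rearrangement is the shortest known way to add it. It asks only that the benzyl and MOM ethers tolerate a neutral oxidant.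

**17 from 8 and 14 (O1–C8a, C4–C4a and O1–C2).** Classical flavone cuts start from an acylphloroglucinol in which three ring A oxygens must first be differentiated. The aryne cut instead draws the 1,2,3-pattern O1/C4/5-O from a symmetrical phenol and joins two fragments of similar size in one operation. The forward reaction must deliver the carboxylate oxygen to the aryne carbon remote from the methoxy group, transfer the acyl group before the aryl anion is protonated, and close ring C in the 6-endo mode.

**8 from 6, 2 and 1 (aryl C–Si and O–S bonds).** A carbamate on 3,5-dimethoxyphenol (1) directs lithiation to C2, between the carbamate and a methoxy group. Silylation gives 6, and carbamate removal with triflation in one flask gives 8. The arene is commercial and symmetrical, so only one ortho position type exists next to the directing group.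

**14 from 12, 11, 10 and 9 (C–CO2H and alkyne carbon).** Corey–Fuchs homologation of aldehyde 11, with CO2 as the electrophile, gives the propiolic acid directly. The two phenols of 3,4-dihydroxybenzaldehyde (9) differ in acidity, which allows MOM at 4-O first (10) and benzyl at 3-O second (11).

## Roads not taken

**Alternative 1:** The cut is C4a–C4 and C4–C3, with carbon monoxide A3 as C4, followed by O1–C2. In the forward step a palladium–bisphosphine catalyst would turn the symmetrical ring A iodide A1 into an acylpalladium species under A3. This acylates the enolate of the α-(MOM-oxy) ketone A2, and methanolic acid then strips the MOM groups and closes ring C to A4.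
- Merits: A4 has the same structure as 21. The 3-oxygen and the free 5-OH arrive in place, so neither the epoxidation (step 9) nor the demethylation (step 10) is needed. On this count the alternative is better than the chosen plan, by two steps after ring formation.
- Weak points: A1 is an electron-rich iodide flanked by two ortho alkoxy groups, so oxidative addition and acyl transfer are both hindered. The α-oxygenated enolate of A2 is a poorer carbon nucleophile, and O-acylation and direct arylation without A3 can compete. A1 and A2 each need several steps.
- Comparison: the chosen plan sets against this a key step whose substrate pattern (an aryne with a neighbouring methoxy group and a carboxylic acid) matches known reactivity, with no gas handling and no double handicap in a single coupling.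

**Alternative 2:** The cut is C8–C8a and C4a–C5, so ring A is built last. The brominated C5=C6 bond of pyranone A5 would take up the 1,1,3-trioxygenated diene A6 in a Diels–Alder reaction, and two eliminations would aromatise ring A to A7.
- Merits: A7 has 5-OH free and 7-OMe in place, so no selective demethylation is required, and the 3-oxygen is already present. The bromine fixes the orientation. This is a shorter and cleaner endgame than the chosen one.
- Weak points: a 4-pyranone is a poor dienophile, since it is a vinylogous ester with partial aromatic character and a donor oxygen on the reacting double bond. Dienes of type A6 are dependable with haloquinones, not with halopyranones. A5 itself requires a long synthesis with a regioselective bromination, and A6 is acid- and moisture-sensitive.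
- Comparison: the chosen plan gives up the pre-differentiated ring A and accepts the chelation-controlled demethylation, in exchange for a ring-forming step with close precedent and two short fragment syntheses.

**Alternative 3:** The cut is C3–C4 and O1–C8a. The lithium enolate of A2 would be acylated on carbon by 2,4,6-trifluorobenzoyl chloride A8, and the enolate oxygen of the resulting diketone would displace an ortho fluorine to give A9.
- Merits: the chemistry is robust and ionic, no aryne precursor has to be made, the 3-oxygen is in place and A8 is commercial. The key step is probably more dependable than the aryne insertion.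
- Weak points: A9 carries fluorine at C5 and C7 where the target has two different oxygens. Methoxide must go to C7 only and a hydroxide equivalent to C5 only. Both positions are activated by the C4 carbonyl, so selectivity is not assured. Double methoxylation would lead back to the very demethylation problem the route tries to avoid. Two or more extra steps under alkoxide and heat have to be borne by the 3-(MOM-oxy) flavone.
- Comparison: the chosen plan has the less certain key step but places both ring A oxygens correctly from the start, with no regiochemical question on ring A afterwards.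

Key step: step 8

## Route

Step 1
Reactants: 1 3,5-dimethoxyphenol
Product: 2 3,5-dimethoxyphenyl N-(propan-2-yl)carbamate
Conditions: i-PrNCO, NEt3 (cat.), CH2Cl2, rt
Reagents that add atoms: isopropyl isocyanate (2-isocyanatopropane), CC(C)N=C=O
Why: Base-catalysed addition of the phenol to the isocyanate (carbamoylation); the N–H carbamate is a strong ortho director after N-silylation and can later be removed under mild E1cB conditions.

Step 2
Reactants: 2 3,5-dimethoxyphenyl N-(propan-2-yl)carbamate
Product: 6 3,5-dimethoxy-2-(trimethylsilyl)phenyl N-(propan-2-yl)carbamate, via N-silyl carbamate 3 (not isolated), via aryllithium 4 (not isolated), via N-silyl ortho-silyl carbamate 5 (not isolated)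
Conditions: TBSOTf, TMEDA, Et2O, 0 °C to rt; n-BuLi (2 equiv), TMEDA, −78 °C; TMSCl, −78 °C to rt; aq NaHSO4
Reagents that add atoms: chlorotrimethylsilane, C[Si](C)(C)Cl
Why: Directed ortho-metalation: N-silylation masks the N–H, and the carbamate together with the neighbouring methoxy group steers n-BuLi to C2, whereas C4 between the two methoxy groups lacks the stronger director. Quenching at −78 °C outruns anionic Fries rearrangement, and the N-silyl group is lost in the acidic wash.

Step 3
Reactants: 6 3,5-dimethoxy-2-(trimethylsilyl)phenyl N-(propan-2-yl)carbamate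
Product: 8 3,5-dimethoxy-2-(trimethylsilyl)phenyl trifluoromethanesulfonate, via ortho-silyl phenol 7 (not isolated)
Conditions: DBU, Et2NH, MeCN, 40 °C; then PhNTf2, rt
Reagents that add atoms: N-phenylbis(trifluoromethanesulfonimide), O=S(=O)(N(c1ccccc1)S(=O)(=O)C(F)(F)F)C(F)(F)F
Why: DBU removes the N–H proton and the carbamate fragments by E1cB to the phenoxide and isopropyl isocyanate, which Et2NH traps as a urea. Triflation of the phenoxide in the same flask means the electron-rich ortho-silyl phenol, prone to protodesilylation, is never isolated.

Step 4
Reactants: 9 3,4-dihydroxybenzaldehyde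
Product: 10 3-hydroxy-4-(methoxymethoxy)benzaldehyde
Conditions: MOMCl (1.05 equiv), K2CO3 (1.1 equiv), acetone, 0 °C to rt
Reagents that add atoms: chloromethyl methyl ether, COCCl
Why: Williamson-type O-alkylation; the 4-OH para to the formyl group is the more acidic phenol, so with a weak base the 4-phenoxide forms and is alkylated selectively.

Step 5
Reactants: 10 3-hydroxy-4-(methoxymethoxy)benzaldehyde
Product: 11 3-(benzyloxy)-4-(methoxymethoxy)benzaldehyde
Conditions: BnBr, K2CO3, DMF, rt
Reagents that add atoms: benzyl bromide, BrCc1ccccc1
Why: Williamson ether synthesis on the only remaining phenol.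

Step 6
Reactants: 11 3-(benzyloxy)-4-(methoxymethoxy)benzaldehyde
Product: 12 2-(benzyloxy)-4-(2,2-dibromoethenyl)-1-(methoxymethoxy)benzene
Conditions: CBr4, PPh3, NEt3, CH2Cl2, 0 °C
Reagents that add atoms: carbon tetrabromide, BrC(Br)(Br)Br
Why: First stage of the Corey–Fuchs reaction (Wittig-type dibromo-olefination); NEt3 buffers traces of HBr so that the MOM acetal survives.

Step 7
Reactants: 12 2-(benzyloxy)-4-(2,2-dibromoethenyl)-1-(methoxymethoxy)benzene
Product: 14 3-[3-(benzyloxy)-4-(methoxymethoxy)phenyl]prop-2-ynoic acid, via lithium acetylide 13 (not isolated)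
Conditions: n-BuLi (2.2 equiv), THF, −78 °C; CO2 (g), −78 to 0 °C; 1 M HCl to pH 3, 0 °C
Reagents that add atoms: carbon dioxide, O=C=O
Why: Second stage of the Corey–Fuchs reaction: bromine–lithium exchange and Fritsch–Buttenberg–Wiechell rearrangement give the lithium acetylide, which is carboxylated by CO2. The low temperature keeps MOM-directed ring lithiation and Wittig rearrangement of the benzyl ether out, and the brief cold acidification spares the MOM group.

Step 8
Reactants: 8 3,5-dimethoxy-2-(trimethylsilyl)phenyl trifluoromethanesulfonate; 14 3-[3-(benzyloxy)-4-(methoxymethoxy)phenyl]prop-2-ynoic acid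
Product: 17 2-[3-(benzyloxy)-4-(methoxymethoxy)phenyl]-5,7-dimethoxy-4H-chromen-4-one, via 3,5-dimethoxybenzyne 15 (not isolated), via ortho-hydroxyaryl ynone 16 (not isolated)
Conditions: 8 (1.5 equiv), CsF (4 equiv), THF, 125 °C, sealed tube
Reagents that add atoms: none
Why: Fluoride attacks silicon in 8 and triflate leaves, giving aryne 15, while further CsF turns 14 into its caesium salt. The methoxy group beside the triple bond withdraws inductively and distorts the aryne, so the carboxylate oxygen adds to the remote aryne carbon (O1–C8a) and the negative charge develops on the carbon flanked by the methoxy group (future C4a). In hot aprotic THF this aryl anion attacks the adjacent ester carbonyl through a four-membered alkoxide, which opens to the ortho-acyl phenoxide of 16; C4–C4a has then formed and the net result is insertion of the aryne into the acyl–oxygen bond. The phenoxide closes ring C by 6-endo-dig conjugate (oxa-Michael) addition to the β-carbon of the ynone (O1–C2), and the C3 anion is protonated by the bifluoride left from the acid. The closest known reaction type is the CsF-mediated insertion of arynes from ortho-silyl aryl triflates into the acyl–oxygen bond of carboxylic acids to give ortho-hydroxyaryl ketones, with in-flask cyclisation when the acid carries an unsaturated acceptor. No stereocentre is formed. Three selectivities are needed: the site of attack on the aryne, secured by the methoxy group next to the triple bond (the second methoxy group, meta to the oxygen-bearing and para to the acyl-bearing carbon, has little influence and becomes 7-OMe); acyl transfer over protonation of the aryl anion, secured by the absence of any proton source stronger than bifluoride and by the high temperature; and 6-endo over 5-exo closure, secured by the polarisation of the ynone, whose β-carbon is the electrophilic site for a free phenoxide in an aprotic medium.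

Step 9
Reactants: 17 2-[3-(benzyloxy)-4-(methoxymethoxy)phenyl]-5,7-dimethoxy-4H-chromen-4-one
Product: 19 2-[3-(benzyloxy)-4-(methoxymethoxy)phenyl]-3-hydroxy-5,7-dimethoxy-4H-chromen-4-one, via 2,3-epoxyflavanone 18 (not isolated)
Conditions: DMDO (acetone solution), CH2Cl2, 0 °C to rt; then p-TsOH·H2O (cat.), CH2Cl2, rt
Reagents that add atoms: dimethyldioxirane, CC1(C)OO1
Why: Dimethyldioxirane epoxidises the C2=C3 bond of flavones under neutral conditions. Acid opens the epoxide at C2 to a cation stabilised by O1 and ring B, and loss of H3 gives the 3-hydroxyflavone (epoxidation–rearrangement); the racemic epoxide 18 loses both stereocentres in the rearrangement.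

Step 10
Reactants: 19 2-[3-(benzyloxy)-4-(methoxymethoxy)phenyl]-3-hydroxy-5,7-dimethoxy-4H-chromen-4-one
Product: 21 2-[3-(benzyloxy)-4-hydroxyphenyl]-3,5-dihydroxy-7-methoxy-4H-chromen-4-one, via 5-hydroxy MOM ether 20 (not isolated)
Conditions: MgI2·OEt2 (4 equiv), toluene/THF, 70 °C; then 2 M HCl, MeOH, 50 °C
Reagents that add atoms: none
Why: Chelation-controlled ether cleavage: magnesium is held between the C4 carbonyl and 5-OMe and iodide removes that methyl group by SN2, while 7-OMe and the benzyl ether have no such chelate. The acidic methanol then breaks the magnesium chelates and transfers the MOM group to methanol (acetal exchange).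

Step 11
Reactants: 21 2-[3-(benzyloxy)-4-hydroxyphenyl]-3,5-dihydroxy-7-methoxy-4H-chromen-4-one
Product: 22 2-[3-(benzyloxy)-4-(sulfooxy)phenyl]-7-methoxy-4-oxo-4H-chromene-3,5-diyl bis(hydrogen sulfate)
Conditions: SO3·NMe3 (excess), NEt3, MeCN, 100 °C (microwave, sealed vial); then Na+-form cation-exchange resin, H2O
Reagents that add atoms: sulfur trioxide–trimethylamine complex, C[N+](C)(C)S(=O)(=O)[O-]
Why: O-Sulfonation of phenols and of the enolic 3-OH by an amine–SO3 complex; excess reagent, base and heat are the known means of carrying per-sulfation of flavonoids through to the hydrogen-bonded 5-OH, and the benzyl ether keeps 3'-O out of the reaction.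

Step 12
Reactants: 22 2-[3-(benzyloxy)-4-(sulfooxy)phenyl]-7-methoxy-4-oxo-4H-chromene-3,5-diyl bis(hydrogen sulfate)
Product: 23 rhamnetin 3,5,4'-tri-O-sulfate, 2-[3-hydroxy-4-(sulfooxy)phenyl]-7-methoxy-4-oxo-4H-chromene-3,5-diyl bis(hydrogen sulfate)
Conditions: H2 (1 atm), Pd/C (10 wt% palladium on carbon), MeOH/H2O, rt
Reagents that add atoms: none
Why: Hydrogenolysis of a benzyl aryl ether at neutral pH; aryl sulfate salts and the flavonol C2=C3 bond are inert under these conditions.

## Compound list

1 | 3,5-dimethoxyphenol | COc1cc(O)cc(OC)c1 | starting material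
2 | 3,5-dimethoxyphenyl N-(propan-2-yl)carbamate | COc1cc(OC)cc(OC(=O)NC(C)C)c1 | intermediate
3 | 3,5-dimethoxyphenyl N-[tert-butyl(dimethyl)silyl]-N-(propan-2-yl)carbamate | COc1cc(OC)cc(OC(=O)N(C(C)C)[Si](C)(C)C(C)(C)C)c1 | intermediate
4 | 2-lithio derivative of 3 (aryllithium, lithium on the carbon between the carbamate and a methoxy group) | COc1cc(OC)c([Li])c(OC(=O)N(C(C)C)[Si](C)(C)C(C)(C)C)c1 | intermediate
5 | 3,5-dimethoxy-2-(trimethylsilyl)phenyl N-[tert-butyl(dimethyl)silyl]-N-(propan-2-yl)carbamate | COc1cc(OC)c([Si](C)(C)C)c(OC(=O)N(C(C)C)[Si](C)(C)C(C)(C)C)c1 | intermediate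
6 | 3,5-dimethoxy-2-(trimethylsilyl)phenyl N-(propan-2-yl)carbamate | COc1cc(OC)c([Si](C)(C)C)c(OC(=O)NC(C)C)c1 | intermediate
7 | 3,5-dimethoxy-2-(trimethylsilyl)phenol (present as its DBU salt) | COc1cc(O)c([Si](C)(C)C)c(OC)c1 | intermediate
8 | 3,5-dimethoxy-2-(trimethylsilyl)phenyl trifluoromethanesulfonate | COc1cc(OC)c([Si](C)(C)C)c(OS(=O)(=O)C(F)(F)F)c1 | intermediate
9 | 3,4-dihydroxybenzaldehyde | O=Cc1ccc(O)c(O)c1 | starting material
10 | 3-hydroxy-4-(methoxymethoxy)benzaldehyde | COCOc1ccc(C=O)cc1O | intermediate
11 | 3-(benzyloxy)-4-(methoxymethoxy)benzaldehyde | COCOc1ccc(C=O)cc1OCc1ccccc1 | intermediate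
12 | 2-(benzyloxy)-4-(2,2-dibromoethenyl)-1-(methoxymethoxy)benzene | COCOc1ccc(C=C(Br)Br)cc1OCc1ccccc1 | intermediate
13 | lithium [3-(benzyloxy)-4-(methoxymethoxy)phenyl]ethynide | [Li]C#Cc1ccc(OCOC)c(OCc2ccccc2)c1 | intermediate
14 | 3-[3-(benzyloxy)-4-(methoxymethoxy)phenyl]prop-2-ynoic acid | OC(=O)C#Cc1ccc(OCOC)c(OCc2ccccc2)c1 | intermediate
15 | 3,5-dimethoxybenzyne (1,2-didehydro-3,5-dimethoxybenzene) | COC1=CC(OC)=CC#C1 | intermediate
16 | 3-[3-(benzyloxy)-4-(methoxymethoxy)phenyl]-1-(2-hydroxy-4,6-dimethoxyphenyl)prop-2-yn-1-one (present as its caesium phenoxide) | COc1cc(O)c(C(=O)C#Cc2ccc(OCOC)c(OCc3ccccc3)c2)c(OC)c1 | intermediate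
17 | 2-[3-(benzyloxy)-4-(methoxymethoxy)phenyl]-5,7-dimethoxy-4H-chromen-4-one | COc1cc(OC)c2c(=O)cc(-c3ccc(OCOC)c(OCc4ccccc4)c3)oc2c1 | intermediate
18 | racemic cis-fused 2,3-epoxide of 17, 1a-[3-(benzyloxy)-4-(methoxymethoxy)phenyl]-4,6-dimethoxy-1a,7a-dihydro-7H-oxireno[2,3-b]chromen-7-one (one enantiomer drawn) | COc1cc(OC)c2C(=O)[C@@H]3O[C@]3(c4ccc(OCOC)c(OCc5ccccc5)c4)Oc2c1 | intermediate
19 | 2-[3-(benzyloxy)-4-(methoxymethoxy)phenyl]-3-hydroxy-5,7-dimethoxy-4H-chromen-4-one | COc1cc(OC)c2c(=O)c(O)c(-c3ccc(OCOC)c(OCc4ccccc4)c3)oc2c1 | intermediate
20 | 2-[3-(benzyloxy)-4-(methoxymethoxy)phenyl]-3,5-dihydroxy-7-methoxy-4H-chromen-4-one | COc1cc(O)c2c(=O)c(O)c(-c3ccc(OCOC)c(OCc4ccccc4)c3)oc2c1 | intermediate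
21 | 2-[3-(benzyloxy)-4-hydroxyphenyl]-3,5-dihydroxy-7-methoxy-4H-chromen-4-one | COc1cc(O)c2c(=O)c(O)c(-c3ccc(O)c(OCc4ccccc4)c3)oc2c1 | intermediate
22 | 2-[3-(benzyloxy)-4-(sulfooxy)phenyl]-7-methoxy-4-oxo-4H-chromene-3,5-diyl bis(hydrogen sulfate) (handled as the trisodium salt) | COc1cc(OS(=O)(=O)O)c2c(=O)c(OS(=O)(=O)O)c(-c3ccc(OS(=O)(=O)O)c(OCc4ccccc4)c3)oc2c1 | intermediate
23 | rhamnetin 3,5,4'-tri-O-sulfate (handled as the trisodium salt) | COc1cc(OS(=O)(=O)O)c2c(=O)c(OS(=O)(=O)O)c(-c3ccc(OS(=O)(=O)O)c(O)c3)oc2c1 | target

## Step count and risks

Total: 12 steps. Longest linear sequence: 9 steps (steps 4 to 12, from 3,4-dihydroxybenzaldehyde); the aryne precursor branch is 3 steps (steps 1 to 3).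

**Step 8 (key step).**
- What may go wrong: protonation of the aryl anion before acyl transfer, which stops the sequence at the aryl ester; thermal decarboxylation of the caesium propiolate at 125 °C; or closure of the phenoxide in the 5-exo mode.
- Fallback: sets out from 6 and 12 and comes back at 17, with C4 supplied by carbon monoxide instead of the carboxyl group. Ipso-iododesilylation of 6 with ICl gives 2-iodo-3,5-dimethoxyphenyl N-(propan-2-yl)carbamate F1. DBU/Et2NH then releases 2-iodo-3,5-dimethoxyphenol F2. Treating 12 with n-BuLi and quenching with aqueous NH4Cl in place of CO2 gives 2-(benzyloxy)-4-ethynyl-1-(methoxymethoxy)benzene F3 by way of 13. Carbonylative Sonogashira coupling of F2 and F3 (PdCl2(PPh3)2, CO, Et2NH) gives ynone 16, which closes to 17 in the amine medium.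

**Step 9.**
- What may go wrong: oxidation at the benzylic C–H bonds of the benzyl ether or on electron-rich ring A by excess dioxirane; or diversion of the epoxide opening into ring contraction.
- Fallback: sets out from 17 and comes back at 19. Deprotonation at C3 with LiN(i-Pr)2 in THF at −78 °C gives the 3-lithioflavone F4. B(OMe)3 converts it into the dimethyl boronate F5, and oxidation of the C–B bond with H2O2/AcOH gives 19.

**Step 10.**
- What may go wrong: with the 3-hydroxyl free, magnesium is first taken up by the 3-oxide/C4 carbonyl chelate and HI is released, so demethylation at C5 may stall. Alternatively iodide may remove the 3'-benzyl ether, which would erase the difference between 3'-O and 4'-O.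
- Fallback: sets out from 19 and comes back at 20. Acetylation (Ac2O, pyridine) gives the 3-acetate F6, which has only the 5-OMe/C4 carbonyl chelation site and no acidic proton. MgI2·OEt2 then gives the 3-acetoxy-5-hydroxy flavone F7. Methanolysis of the acetate (K2CO3, MeOH) gives 20, which enters the acidic methanol stage of step 10.

**Step 11.**
- What may go wrong: incomplete sulfation at the hydrogen-bonded 5-OH, leaving mixtures of di- and trisulfate salts that are hard to separate; or ring sulfonation of ring A under the forcing conditions.
- Fallback: sets out from 21 and comes back at 22, by way of neutral sulfate diesters. The three hydroxyls are deprotonated with NaH in THF/DMF and treated with 2,2,2-trichloroethyl chlorosulfate to give the tris(2,2,2-trichloroethyl sulfate) F8, which can be purified on silica. Reductive removal of the trichloroethyl groups with Zn and HCO2NH4 in MeOH gives 22.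

## Further compounds

F1 | step 8 | 2-iodo-3,5-dimethoxyphenyl N-(propan-2-yl)carbamate | COc1cc(OC)c(I)c(OC(=O)NC(C)C)c1
F2 | step 8 | 2-iodo-3,5-dimethoxyphenol | COc1cc(O)c(I)c(OC)c1
F3 | step 8 | 2-(benzyloxy)-4-ethynyl-1-(methoxymethoxy)benzene | C#Cc1ccc(OCOC)c(OCc2ccccc2)c1
F4 | step 9 | 2-[3-(benzyloxy)-4-(methoxymethoxy)phenyl]-3-lithio-5,7-dimethoxy-4H-chromen-4-one | COc1cc(OC)c2c(=O)c([Li])c(-c3ccc(OCOC)c(OCc4ccccc4)c3)oc2c1
F5 | step 9 | dimethyl {2-[3-(benzyloxy)-4-(methoxymethoxy)phenyl]-5,7-dimethoxy-4-oxo-4H-chromen-3-yl}boronate | COB(OC)c1c(-c2ccc(OCOC)c(OCc3ccccc3)c2)oc2cc(OC)cc(OC)c2c1=O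
F6 | step 10 | 2-[3-(benzyloxy)-4-(methoxymethoxy)phenyl]-5,7-dimethoxy-4-oxo-4H-chromen-3-yl acetate | COc1cc(OC)c2c(=O)c(OC(C)=O)c(-c3ccc(OCOC)c(OCc4ccccc4)c3)oc2c1
F7 | step 10 | 2-[3-(benzyloxy)-4-(methoxymethoxy)phenyl]-5-hydroxy-7-methoxy-4-oxo-4H-chromen-3-yl acetate | COc1cc(O)c2c(=O)c(OC(C)=O)c(-c3ccc(OCOC)c(OCc4ccccc4)c3)oc2c1
F8 | step 11 | 2-{3-(benzyloxy)-4-[(2,2,2-trichloroethoxy)sulfonyloxy]phenyl}-7-methoxy-4-oxo-4H-chromene-3,5-diyl bis(2,2,2-trichloroethyl) bis(sulfate) | COc1cc(OS(=O)(=O)OCC(Cl)(Cl)Cl)c2c(=O)c(OS(=O)(=O)OCC(Cl)(Cl)Cl)c(-c3ccc(OS(=O)(=O)OCC(Cl)(Cl)Cl)c(OCc4ccccc4)c3)oc2c1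
A1 | alternative 1 | 2-iodo-5-methoxy-1,3-bis(methoxymethoxy)benzene | COCOc1cc(OC)cc(OCOC)c1I
A2 | alternative 1 | 1-[3-(benzyloxy)-4-(methoxymethoxy)phenyl]-2-(methoxymethoxy)ethan-1-one | COCOCC(=O)c1ccc(OCOC)c(OCc2ccccc2)c1
A3 | alternative 1 | carbon monoxide | [C-]#[O+]
A4 | alternative 1 | 2-[3-(benzyloxy)-4-hydroxyphenyl]-3,5-dihydroxy-7-methoxy-4H-chromen-4-one | COc1cc(O)c2c(=O)c(O)c(-c3ccc(O)c(OCc4ccccc4)c3)oc2c1
A5 | alternative 2 | 2-[3-(benzyloxy)-4-(methoxymethoxy)phenyl]-5-bromo-3-(methoxymethoxy)-4H-pyran-4-one | COCOc1c(-c2ccc(OCOC)c(OCc3ccccc3)c2)occ(Br)c1=O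
A6 | alternative 2 | [(1,3-dimethoxybuta-1,3-dien-1-yl)oxy]trimethylsilane | COC(=C)C=C(OC)O[Si](C)(C)C
A7 | alternative 2 | 2-[3-(benzyloxy)-4-(methoxymethoxy)phenyl]-5-hydroxy-7-methoxy-3-(methoxymethoxy)-4H-chromen-4-one | COCOc1c(-c2ccc(OCOC)c(OCc3ccccc3)c2)oc2cc(OC)cc(O)c2c1=O
A8 | alternative 3 | 2,4,6-trifluorobenzoyl chloride | O=C(Cl)c1c(F)cc(F)cc1F
A9 | alternative 3 | 2-[3-(benzyloxy)-4-(methoxymethoxy)phenyl]-5,7-difluoro-3-(methoxymethoxy)-4H-chromen-4-one | COCOc1c(-c2ccc(OCOC)c(OCc3ccccc3)c2)oc2cc(F)cc(F)c2c1=O
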